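## Structural features

The target is a flavanone: benzene ring A is fused along the C4a–C8a bond to the dihydropyranone ring C, which carries the phenyl ring B at C2. Ring A is substituted at five of its six carbons, with three oxygens in a 1,3,5 relation (O1 at C8a, the free hydroxyl at C5, the methyl ether at C7) and a 3-hydroxy-3-methylbutyl chain at C8, so that only C6 bears hydrogen. C2 (S) is the only stereocentre; it has no stereogenic neighbour, but it is benzylic, bound to the aryl ether oxygen O1 and β to the C4 ketone. This makes it fragile: base enolises C3 and expels the O1 phenoxide (ring-opening to the chalcone and unselective reclosure), and hydrogenolysis can attack the benzylic C2–O1 bond. The tertiary alcohol is acid-labile (dehydration, or cyclisation onto an ortho phenol in open-chain intermediates), and the C5 hydroxyl is hydrogen-bonded to the C4 carbonyl. The real difficulty is twofold: to place three different oxygen functions and the chain on ring A without ambiguity, and to attach ring C with its stereocentre under conditions that do not scramble C2. The key step exploits the fact that ring C is tied to ring A by two bonds, O1–C8a and C4–C4a, at adjacent ring carbons, which are the two ends of an aryne, while O1, C2, C3 and C4 with ring B and the stereocentre map onto an enantiopure 3-hydroxy-3-phenylpropanoate.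

## Logic of the disconnections

**23 ⇒ 22.** The two O–CH2Ph bonds (at O5 and at the tertiary oxygen of the chain) are cut. Both hydroxyls have to be masked in the aryne step: a free O–H would protonate the aryl anion, and the tertiary alkoxide would capture the aryne through a six-membered ring. With benzyl on both, one neutral hydrogenolysis ends the synthesis and neither acid nor base touches the flavanone. The demand is that hydrogenolysis stops before the benzylic C2–O1 bond or the ketone is reduced.

**22 ⇒ 18 + 19 (through 20 and 21).** The bonds O1–C8a and C4–C4a are cut. This opens ring C and divides the molecule into ring A with its chain (18) and the O1–C2–C3–C4 unit with ring B (19), two pieces of similar size; the stereocentre is bought with 19 and only has to be preserved. The demands are that the alkoxide 20 adds to C8a and not C4a of 21, that the C4a carbanion acylates faster than it is protonated, and that 20 and 22 survive the basic medium.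

**18 ⇒ 16 ⇒ 15.** The S–O bond of the triflate and then the carbamoyl C–O bond are cut. An ortho-silyl aryl triflate is best reached from the ortho-silyl phenol, and the phenol from the carbamate that directed the silylation. The demand is that the carbamate, flanked on both sides, is removed without acid, because the aryl–silicon bond on this electron-rich ring is prone to protodesilylation.

**15 ⇒ 12 + 13 (through 14).** The C4a–Si bond is cut. C4a is the only unsubstituted position ortho to the carbamate and also lies next to the O5 ether, so directed metalation places silicon there and nowhere else. The demand is a carbamate that tolerates alkyllithium at low temperature and a metalation that is faster than deprotonation of the benzylic ether positions.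

**12 ⇒ 11 + 2, and 11 ⇒ 9 + 10.** The tertiary O–CH2Ph bond and then the carbamoyl O–C(O) bond are cut. The order matters: in 9 the phenol is far more reactive than the tertiary alcohol towards any electrophile, so it is capped first with the group that is needed anyway as director. The demand on that group is stability to the NaH used for the tertiary ether, which is why a tertiary (N,N-dialkyl) carbamate is chosen.

**9 ⇒ 6 + 7 (through 8).** The two C–CH3 bonds at the carbinol carbon are cut. The lactone of 6 is at once the ester that becomes the tertiary alcohol and the mask of the one phenol that must stay free; its opening differentiates the future O1 from the two other oxygens of ring A at no cost. The demand is a non-acidic work-up, since 9 cyclises readily to a chroman.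

**6 ⇒ 5.** The C3–C4 double bond of the coumarin is reintroduced. The demand is a hydrogenation that saturates this bond and leaves the aryl benzyl ether alone.

**5 ⇒ 3 + 4, and 3 ⇒ 1 + 2.** The O–CH3 bond at O5 and the O–CH2Ph bond at O7 of the coumarin are cut. 1 already contains ring A, the three oxygens, the two chain carbons and the lactone in the right places. The demand is that the first alkylation discriminates between the two phenols, which rests on the higher acidity and better accessibility of the 7-hydroxyl.

## Other disconnections considered

**Alternative 1:** retentive palladium O-arylation.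
- **Cut and key step.** Only the aryl ether bond O1–C8a is cut, on a substrate whose C4 is masked as a 1,3-dithiane. The chloro alcohol A2 would be cyclised to A1 by zerovalent palladium, formed from Pd(OAc)2 and a bulky biaryl di-tert-butylphosphine with Cs2CO3. The palladium inserts into C8a–Cl and couples with the C2 hydroxyl; the C2–O bond is not touched, so the configuration of A2 is retained.
- **In favour.** Intramolecular palladium-catalysed etherification of secondary alcohols is an established reaction class; on precedent this alternative is better than the chosen plan. The site of closure is fixed by the position of chlorine and does not depend on aryne polarisation; this is also better. The ketone is masked during the coupling, so no enolisable flavanone meets base; on this point the alternative is at least equal.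
- **Against.** Two thioether sulfurs in the same molecule are strong ligands for palladium. The C8a–Cl bond sits on an electron-rich ring between the C8 chain and the quaternary dithiane carbon, so oxidative addition is slow. The palladium alkoxide of a secondary benzylic alcohol can undergo β-hydride elimination.
- **Comparison.** In structural terms one ring bond is formed, and the whole C2–C3–C4 chain must be attached to ring A beforehand in a linear sequence; the chosen plan forms two bonds and joins two halves. After A1 three unmasking operations remain (dithiane hydrolysis, which must precede any hydrogenolysis, then desilylation and debenzylation) against one. The alternative is more secure in mechanism but less convergent and longer.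

**Alternative 2:** ring-closing metathesis to a cyclic silyl enol ether.
- **Cut and key step.** The cut is C3=C4 at the oxidation level of a silyl enol ether. The diene A4, an aryl 1-phenylallyl ether with a neighbouring 1-silyloxyvinyl group, would be closed by the second-generation Grubbs catalyst (H2IMes)(PCy3)Cl2Ru=CHPh to the 2H-chromene A3.
- **In favour.** The conditions are neutral. The ketone is released from A3 by mild hydrolysis and never meets base; on this point the alternative is better than the chosen plan. Metathesis of silyl enol ethers is a known reaction class, so it is also better on precedent. The stereocentre of A4 could come from a catalytic asymmetric allylic etherification instead of a purchased chiral ester, which is an equal solution.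
- **Against.** The enol ether olefin is 1,1-disubstituted, electron-rich and flanked by two ortho substituents, so it is a poor metathesis partner. The C2–H of A4 and A3 is allylic, benzylic and oxygen-bound; ionisation or double-bond migration by ruthenium hydride species would destroy the stereocentre. The silyl enol ether is hydrolytically labile during its preparation.
- **Comparison.** One bond is formed in the key step against two. Before it, an acetyl group, the chiral allyl ether and the enol silane have to be installed on the hindered ring; after it, three operations remain (hydrolysis, desilylation, hydrogenolysis). The alternative is milder towards the product but longer, and the stereocentre is exposed where the chosen plan only has to carry it through one step.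

**Alternative 3:** enantioselective carbene insertion into the benzyl ether C–H.
- **Cut and key step.** The cut is C2–C3. The diazo ketone A6 would lose N2 on Rh2(PTTL)4, dirhodium tetrakis(N-phthaloyl-tert-leucinate), in the enantiomer that leads to the 2S series (chosen by trial), and the carbene at C3 would insert into a benzylic C–H of the O1-benzyl group to give A5. C2–C3, ring C and the stereocentre are created in one event.
- **In favour.** Ring B and C2 come from a plain benzyl ether and no chiral building block is needed; in atom and step economy up to the key step this alternative is better than the chosen plan. The stereocentre is made catalytically. After A5 a single desilylation remains, which is equal to the single hydrogenolysis of the chosen plan.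
- **Against.** The carbene carries only an acyl group and is therefore unselective. Closure of a six-membered ring by C–H insertion competes with attack on the O1 lone pair (a five-membered oxonium ylide followed by benzyl migration) and with addition to the benzyl arene. The sense and level of asymmetric induction rest entirely on the catalyst and are uncertain for insertion next to an aryl ether oxygen. A6 has to be made from a doubly ortho-substituted benzoic acid with a hazardous diazoalkane.
- **Comparison.** The alternative is shorter on paper, but both its chemoselectivity and its enantiocontrol are less secure than the single regiochemical question of the chosen plan, where the configuration is bought and only has to be preserved.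

Key step: step 10

**Remark on the chemistry:** the aryne precursor 18 is numbered as a phenyl triflate with the benzyloxy group at position 5, next to the silyl carbon. A 4-benzyloxy locant would put that oxygen para to the triflate and could not lead to a 5,7-dioxygenated flavanone. The phenol is carbamoylated before the tertiary alcohol is benzylated, and with a tertiary (N,N-diethyl) carbamate, because a free phenol would be benzylated first and a secondary carbamate would not survive NaH.

## Route

Step 1
Reactants: 1 5,7-dihydroxycoumarin; 2 benzyl bromide
Product: 3 7-(benzyloxy)-5-hydroxycoumarin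
Conditions: BnBr (1.0 equiv), K2CO3 (1.0 equiv), DMF, 0 °C → rt
Reagents that add atoms: benzyl bromide, BrCc1ccccc1
Why: Williamson ether synthesis; the 7-hydroxyl is the more acidic phenol (its phenoxide is conjugated para through C4a with the unsaturated lactone) and is less hindered than the 5-hydroxyl beside the peri C4–H, so one equivalent of base and halide should give mainly the O7 mono-ether.

Step 2
Reactants: 3 7-(benzyloxy)-5-hydroxycoumarin; 4 iodomethane
Product: 5 7-(benzyloxy)-5-methoxycoumarin
Conditions: MeI (1.5 equiv), K2CO3 (2 equiv), acetone, reflux
Reagents that add atoms: iodomethane, CI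
Why: Williamson O-methylation of the only remaining phenol; the lactone and the benzyl ether are inert to K2CO3 in acetone.

Step 3
Reactants: 5 7-(benzyloxy)-5-methoxycoumarin
Product: 6 7-(benzyloxy)-5-methoxychroman-2-one
Conditions: H2 (4 atm), RhCl(PPh3)3 (5 mol %), toluene/THF, 60 °C
Reagents that add atoms: none
Why: Homogeneous alkene hydrogenation; the rhodium catalyst should saturate the electron-poor cis-disubstituted C3=C4 bond of the unsaturated lactone and, unlike heterogeneous palladium, does not hydrogenolyse the aryl benzyl ether.

Step 4
Reactants: 6 7-(benzyloxy)-5-methoxychroman-2-one; 7 methylmagnesium bromide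
Product: 9 5-(benzyloxy)-2-(3-hydroxy-3-methylbutyl)-3-methoxyphenol, via aryl methyl ketone 8 (not isolated)
Conditions: MeMgBr (3.5 equiv), THF, 0 °C → rt; aq. NH4Cl
Reagents that add atoms: methylmagnesium bromide, C[Mg]Br
Why: Twofold Grignard addition to an aryl lactone; the first addition collapses to ketone 8 with release of the phenoxide and the second gives the tertiary alkoxide, so the lactone oxygen emerges as the one free phenol of ring A (the future O1), and the neutral work-up avoids acid-induced cyclisation of the tertiary alcohol onto that phenol.

Step 5
Reactants: 9 5-(benzyloxy)-2-(3-hydroxy-3-methylbutyl)-3-methoxyphenol; 10 N,N-diethylcarbamoyl chloride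
Product: 11 5-(benzyloxy)-2-(3-hydroxy-3-methylbutyl)-3-methoxyphenyl N,N-diethylcarbamate
Conditions: ClCONEt2 (1.2 equiv), K2CO3 (2 equiv), MeCN, 80 °C
Reagents that add atoms: N,N-diethylcarbamoyl chloride, CCN(CC)C(=O)Cl
Why: O-Carbamoylation of a phenoxide; K2CO3 ionises only the phenol, the hindered neutral tertiary alcohol does not compete, and the N,N-diethyl carbamate is chosen because it withstands NaH and alkyllithium, whereas a secondary carbamate would fragment under base.

Step 6
Reactants: 11 5-(benzyloxy)-2-(3-hydroxy-3-methylbutyl)-3-methoxyphenyl N,N-diethylcarbamate; 2 benzyl bromide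
Product: 12 5-(benzyloxy)-2-[3-(benzyloxy)-3-methylbutyl]-3-methoxyphenyl N,N-diethylcarbamate
Conditions: NaH (1.5 equiv), BnBr (1.5 equiv), Bu4NI (0.1 equiv), THF, 0 → 60 °C
Reagents that add atoms: benzyl bromide, BrCc1ccccc1
Why: Williamson etherification of a tertiary sodium alkoxide, helped by benzyl iodide formed in the flask; the phenol is already capped and the diethyl carbamate is a poor acyl donor, so transfer of the carbamoyl group to the alkoxide through an eight-membered ring should not compete.

Step 7
Reactants: 12 5-(benzyloxy)-2-[3-(benzyloxy)-3-methylbutyl]-3-methoxyphenyl N,N-diethylcarbamate; 13 chlorotrimethylsilane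
Product: 15 5-(benzyloxy)-2-[3-(benzyloxy)-3-methylbutyl]-3-methoxy-6-(trimethylsilyl)phenyl N,N-diethylcarbamate, via aryllithium 14 (not isolated)
Conditions: s-BuLi (1.3 equiv), TMEDA (1.3 equiv), THF, −78 °C; TMSCl (1.6 equiv), −78 °C → rt; aq. NH4Cl
Reagents that add atoms: chlorotrimethylsilane, C[Si](C)(C)Cl
Why: Directed ortho-metalation; the carbamate is the strongest directing group on the ring, its only free ortho position (the future C4a) also lies next to the benzyloxy oxygen, so 14 should form there at −78 °C and is silylated before any anionic carbamoyl migration can set in.

Step 8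
Reactants: 15 5-(benzyloxy)-2-[3-(benzyloxy)-3-methylbutyl]-3-methoxy-6-(trimethylsilyl)phenyl N,N-diethylcarbamate
Product: 16 5-(benzyloxy)-2-[3-(benzyloxy)-3-methylbutyl]-3-methoxy-6-(trimethylsilyl)phenol
Conditions: LiAlH4 (3 equiv), THF, 0 °C → reflux; aq. potassium sodium tartrate
Reagents that add atoms: none
Why: Reductive cleavage of an aryl carbamate; hydride adds to the carbamoyl carbon, which stands one atom away from the ring and is not shielded by the two flanking groups, the phenoxide is expelled, and ethers and the aryl–silicon bond are inert to hydride while the non-acidic work-up avoids protodesilylation.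

Step 9
Reactants: 16 5-(benzyloxy)-2-[3-(benzyloxy)-3-methylbutyl]-3-methoxy-6-(trimethylsilyl)phenol; 17 trifluoromethanesulfonic anhydride
Product: 18 5-(benzyloxy)-2-[3-(benzyloxy)-3-methylbutyl]-3-methoxy-6-(trimethylsilyl)phenyl trifluoromethanesulfonate
Conditions: Tf2O (1.2 equiv), pyridine (3 equiv), CH2Cl2, −20 → 0 °C
Reagents that add atoms: trifluoromethanesulfonic anhydride, O=S(=O)(OS(=O)(=O)C(F)(F)F)C(F)(F)F
Why: O-Sulfonylation of a phenol; the hindered but acidic phenol reacts at oxygen, and the cold, pyridine-buffered medium protects the acid-sensitive aryl–silicon bond and the benzyl ethers.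

Step 10
Reactants: 18 5-(benzyloxy)-2-[3-(benzyloxy)-3-methylbutyl]-3-methoxy-6-(trimethylsilyl)phenyl trifluoromethanesulfonate; 19 methyl (S)-3-hydroxy-3-phenylpropanoate
Product: 22 (S)-5-(benzyloxy)-8-[3-(benzyloxy)-3-methylbutyl]-7-methoxyflavanone, via sodium alkoxide 20 (not isolated), via aryne 21 (not isolated)
Conditions: 19 (1.2 equiv), NaH (1.15 equiv), THF, 0 °C; then 18 (1.0 equiv), KF (3 equiv), 18-crown-6 (3 equiv), THF, 0 °C → rt; AcOH (2 equiv), 0 °C
Reagents that add atoms: methyl (S)-3-hydroxy-3-phenylpropanoate, COC(=O)C[C@H](O)c1ccccc1
Why: Proposed new method: fluoride attacks silicon in 18 and the triflate leaves, giving aryne 21 across C4a–C8a; the preformed alkoxide 20 adds at C8a (O1–C8a) and the resulting C4a aryl anion attacks the ester carbonyl and expels methoxide (C4–C4a). The closest known reaction type is the fluoride-induced annulation of arynes with salicylate esters to xanthones, where O-arylation is likewise followed by intramolecular acyl substitution; new here is an aliphatic secondary alkoxide that carries an enolisable ester. Ring C is closed by a 6-exo-trig acyl substitution of the aryl anion on the ester, after the intermolecular O-arylation. No stereocentre is created: C2 comes from 19 and its C–O bond is never broken, so the S configuration should be carried over unchanged. The selectivity needed is attack at C8a and not C4a; the benzyloxy group at C5 distorts and polarises the aryne so that the nucleophile enters at the remote carbon and the charge develops next to the electron-withdrawing oxygen, a preference that has to override the steric demand of the C8 chain. Protonation of the aryl anion is suppressed because 20 is made with NaH (hydrogen escapes), the solvent is THF and no O–H or N–H group is present. The low temperature, the near-stoichiometric amount of 20 and the cold AcOH quench are meant to limit retro-aldol cleavage of 20 and opening of ring C in 22 by the liberated methoxide, either of which would erode the configuration at C2.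

Step 11
Reactants: 22 (S)-5-(benzyloxy)-8-[3-(benzyloxy)-3-methylbutyl]-7-methoxyflavanone
Product: 23 (S)-5-hydroxy-8-(3-hydroxy-3-methylbutyl)-7-methoxyflavanone
Conditions: H2 (1 atm), 10% Pd/C, EtOAc, rt
Reagents that add atoms: none
Why: Catalytic hydrogenolysis of benzyl ethers; the aryl benzyl ether should cleave fast and the tertiary alkyl benzyl ether more slowly at its unhindered CH2, the neutral medium cannot epimerise C2, and the reaction is stopped once both ethers are gone so that the benzylic C2–O1 bond and the hydrogen-bonded C4 ketone stay intact.

## Compound list

1 | 5,7-dihydroxycoumarin | O=c1ccc2c(O)cc(O)cc2o1 | starting material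
2 | benzyl bromide | BrCc1ccccc1 | starting material
3 | 7-(benzyloxy)-5-hydroxycoumarin | O=c1ccc2c(O)cc(OCc3ccccc3)cc2o1 | intermediate
4 | iodomethane | CI | starting material
5 | 7-(benzyloxy)-5-methoxycoumarin | COc1cc(OCc2ccccc2)cc2oc(=O)ccc12 | intermediate
6 | 7-(benzyloxy)-5-methoxychroman-2-one | COc1cc(OCc2ccccc2)cc2OC(=O)CCc12 | intermediate
7 | methylmagnesium bromide | C[Mg]Br | starting material
8 | 4-[4-(benzyloxy)-2-hydroxy-6-methoxyphenyl]butan-2-one, present as its bromomagnesium phenoxide (not isolated) | CC(=O)CCc1c(OC)cc(OCc2ccccc2)cc1O[Mg]Br | intermediate
9 | 5-(benzyloxy)-2-(3-hydroxy-3-methylbutyl)-3-methoxyphenol | COc1cc(OCc2ccccc2)cc(O)c1CCC(C)(C)O | intermediate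
10 | N,N-diethylcarbamoyl chloride | CCN(CC)C(=O)Cl | starting material
11 | 5-(benzyloxy)-2-(3-hydroxy-3-methylbutyl)-3-methoxyphenyl N,N-diethylcarbamate | CCN(CC)C(=O)Oc1cc(OCc2ccccc2)cc(OC)c1CCC(C)(C)O | intermediate
12 | 5-(benzyloxy)-2-[3-(benzyloxy)-3-methylbutyl]-3-methoxyphenyl N,N-diethylcarbamate | CCN(CC)C(=O)Oc1cc(OCc2ccccc2)cc(OC)c1CCC(C)(C)OCc1ccccc1 | intermediate
13 | chlorotrimethylsilane | C[Si](C)(C)Cl | starting material
14 | 5-(benzyloxy)-2-[3-(benzyloxy)-3-methylbutyl]-6-lithio-3-methoxyphenyl N,N-diethylcarbamate (not isolated) | CCN(CC)C(=O)Oc1c([Li])c(OCc2ccccc2)cc(OC)c1CCC(C)(C)OCc1ccccc1 | intermediate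
15 | 5-(benzyloxy)-2-[3-(benzyloxy)-3-methylbutyl]-3-methoxy-6-(trimethylsilyl)phenyl N,N-diethylcarbamate | CCN(CC)C(=O)Oc1c([Si](C)(C)C)c(OCc2ccccc2)cc(OC)c1CCC(C)(C)OCc1ccccc1 | intermediate
16 | 5-(benzyloxy)-2-[3-(benzyloxy)-3-methylbutyl]-3-methoxy-6-(trimethylsilyl)phenol | COc1cc(OCc2ccccc2)c([Si](C)(C)C)c(O)c1CCC(C)(C)OCc1ccccc1 | intermediate
17 | trifluoromethanesulfonic anhydride | O=S(=O)(OS(=O)(=O)C(F)(F)F)C(F)(F)F | starting material
18 | 5-(benzyloxy)-2-[3-(benzyloxy)-3-methylbutyl]-3-methoxy-6-(trimethylsilyl)phenyl trifluoromethanesulfonate | COc1cc(OCc2ccccc2)c([Si](C)(C)C)c(OS(=O)(=O)C(F)(F)F)c1CCC(C)(C)OCc1ccccc1 | intermediate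
19 | methyl (S)-3-hydroxy-3-phenylpropanoate | COC(=O)C[C@H](O)c1ccccc1 | starting material
20 | sodium (S)-3-methoxy-3-oxo-1-phenylpropan-1-olate (not isolated) | COC(=O)C[C@H]([O-])c1ccccc1.[Na+] | intermediate
21 | 3-(benzyloxy)-6-[3-(benzyloxy)-3-methylbutyl]-5-methoxybenzyne (not isolated) | COC1=C(CCC(C)(C)OCc2ccccc2)C#CC(OCc2ccccc2)=C1 | intermediate
22 | (S)-5-(benzyloxy)-8-[3-(benzyloxy)-3-methylbutyl]-7-methoxyflavanone | COc1cc(OCc2ccccc2)c2c(c1CCC(C)(C)OCc1ccccc1)O[C@H](c1ccccc1)CC2=O | intermediate
23 | (S)-5-hydroxy-8-(3-hydroxy-3-methylbutyl)-7-methoxyflavanone | COc1cc(O)c2c(c1CCC(C)(C)O)O[C@H](c1ccccc1)CC2=O | target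

## Step count and least certain steps

Total: 11 steps. Longest linear sequence: 11 steps (1 to 23); 19 is purchased.

**Step 10 (key step, the proposed new method).**
- What may go wrong: the C4a carbanion may be quenched before it acylates, by proton transfer from the acidic α-methylene of its own ester through a six-membered transition state, followed by β-elimination of the aryloxide. The alkoxide 20 may fragment by retro-aldol cleavage before it meets the short-lived aryne. Addition at C4a would give the regioisomeric ring fusion. The liberated methoxide may open ring C and so erode the configuration at C2.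
- Fallback (known reactions only): it sets out from 12 and comes back at 22.
  - LiAlH4 in THF would cleave the still unhindered carbamate of 12 to 5-(benzyloxy)-2-[3-(benzyloxy)-3-methylbutyl]-3-methoxyphenol F1.
  - A Mitsunobu reaction (PPh3, diisopropyl azodicarboxylate, toluene, 0 °C) of F1 with the commercial enantiomeric ester, methyl (R)-3-hydroxy-3-phenylpropanoate F2, should form the O1–C2 bond with inversion and give methyl (S)-3-{5-(benzyloxy)-2-[3-(benzyloxy)-3-methylbutyl]-3-methoxyphenoxy}-3-phenylpropanoate F3.
  - Saponification (LiOH, THF/H2O, 0 °C) would give (S)-3-{5-(benzyloxy)-2-[3-(benzyloxy)-3-methylbutyl]-3-methoxyphenoxy}-3-phenylpropanoic acid F4.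
  - The mixed anhydride of F4 with (CF3CO)2O (CH2Cl2, 0 °C) should acylate C4a, the only free position ortho to O1 and one activated by three oxygens, in an intramolecular Friedel–Crafts reaction that closes ring C and gives 22.
  - This fallback makes the O1–C2 and C4–C4a bonds one after the other, needs three more steps, and exposes the benzylic ether to acid.

**Step 1.**
- What may go wrong: insufficient discrimination between the two phenols of 1 (alkylation at O5, or at both oxygens), because both phenoxides are conjugated with the lactone.
- Fallback: it sets out from 2 and comes back at 5, so that step 2 is no longer needed.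
  - The catalogue compound 2,4-dihydroxy-6-methoxybenzaldehyde F5 is benzylated with 2 (K2CO3, 1 equiv, acetone, reflux). The 2-hydroxyl is locked in a hydrogen bond to the formyl group, so only the 4-hydroxyl should react, giving 4-(benzyloxy)-2-hydroxy-6-methoxybenzaldehyde F6.
  - A Wittig reaction of F6 with methyl (triphenylphosphoranylidene)acetate in refluxing N,N-diethylaniline forms the cinnamate, which lactonises in the same flask to 5.
  - Here the oxygen pattern is fixed by the hydrogen bond and no longer by relative acidity.

**Step 3.**
- What may go wrong: slow or incomplete hydrogenation, because the double bond is part of an electron-rich coumarin and is flanked by the peri methoxy group.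
- Fallback: it sets out from 5 and comes back at 6.
  - H2 over 10% Pd/C in EtOAc/MeOH saturates the double bond and, unavoidably, removes the benzyl group, giving 7-hydroxy-5-methoxychroman-2-one F7.
  - The single phenol of F7 is benzylated again with 2 (K2CO3, acetone) to give 6.
  - This costs one step and makes no demand on chemoselectivity.

**Step 11.**
- What may go wrong: over-reduction (hydrogenolysis of the benzylic C2–O1 bond or reduction of the ketone) during the longer exposure that the hindered tertiary benzyl ether needs.
- Fallback: it sets out from 22 and comes back at 23.
  - The alkyl benzyl ether is removed first by oxidation and not by reduction: DDQ in wet CH2Cl2 under visible-light irradiation abstracts hydride from the benzylic CH2 of the tertiary ether, whose oxygen lone pair is not delocalised into an arene, and hydrolysis gives (S)-5-(benzyloxy)-8-(3-hydroxy-3-methylbutyl)-7-methoxyflavanone F8.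
  - A brief hydrogenolysis (H2, 10% Pd/C, EtOAc) then removes the fast-cleaving aryl benzyl ether to give 23.

## Further compounds

F1 | step 10 | 5-(benzyloxy)-2-[3-(benzyloxy)-3-methylbutyl]-3-methoxyphenol | COc1cc(OCc2ccccc2)cc(O)c1CCC(C)(C)OCc1ccccc1
F2 | step 10 | methyl (R)-3-hydroxy-3-phenylpropanoate (purchased reagent of the fallback) | COC(=O)C[C@@H](O)c1ccccc1
F3 | step 10 | methyl (S)-3-{5-(benzyloxy)-2-[3-(benzyloxy)-3-methylbutyl]-3-methoxyphenoxy}-3-phenylpropanoate | COC(=O)C[C@H](Oc1cc(OCc2ccccc2)cc(OC)c1CCC(C)(C)OCc1ccccc1)c1ccccc1
F4 | step 10 | (S)-3-{5-(benzyloxy)-2-[3-(benzyloxy)-3-methylbutyl]-3-methoxyphenoxy}-3-phenylpropanoic acid | OC(=O)C[C@H](Oc1cc(OCc2ccccc2)cc(OC)c1CCC(C)(C)OCc1ccccc1)c1ccccc1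
F5 | step 1 | 2,4-dihydroxy-6-methoxybenzaldehyde (purchased starting material of the fallback) | COc1cc(O)cc(O)c1C=O
F6 | step 1 | 4-(benzyloxy)-2-hydroxy-6-methoxybenzaldehyde | COc1cc(OCc2ccccc2)cc(O)c1C=O
F7 | step 3 | 7-hydroxy-5-methoxychroman-2-one | COc1cc(O)cc2OC(=O)CCc12
F8 | step 11 | (S)-5-(benzyloxy)-8-(3-hydroxy-3-methylbutyl)-7-methoxyflavanone | COc1cc(OCc2ccccc2)c2c(c1CCC(C)(C)O)O[C@H](c1ccccc1)CC2=O
A1 | alternative 1 | (S)-5-(benzyloxy)-7-methoxy-8-(3-methyl-3-triethylsilyloxybutyl)flavanone 4-(propane-1,3-diyl dithioketal) | COc1cc(OCc2ccccc2)c2c(c1CCC(C)(C)O[Si](CC)(CC)CC)O[C@H](c1ccccc1)CC21SCCCS1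
A2 | alternative 1 | (S)-2-{2-[6-(benzyloxy)-2-chloro-4-methoxy-3-(3-methyl-3-triethylsilyloxybutyl)phenyl]-1,3-dithian-2-yl}-1-phenylethanol | COc1cc(OCc2ccccc2)c(c(Cl)c1CCC(C)(C)O[Si](CC)(CC)CC)C1(C[C@H](O)c2ccccc2)SCCCS1
A3 | alternative 2 | (S)-5-(benzyloxy)-4-(tert-butyldimethylsilyloxy)-7-methoxy-8-(3-methyl-3-triethylsilyloxybutyl)-2-phenyl-2H-chromene | COc1cc(OCc2ccccc2)c2c(c1CCC(C)(C)O[Si](CC)(CC)CC)O[C@H](c1ccccc1)C=C2O[Si](C)(C)C(C)(C)C
A4 | alternative 2 | tert-butyl({1-[6-(benzyloxy)-4-methoxy-3-(3-methyl-3-triethylsilyloxybutyl)-2-{[(1S)-1-phenylprop-2-en-1-yl]oxy}phenyl]ethenyl}oxy)dimethylsilane | COc1cc(OCc2ccccc2)c(C(=C)O[Si](C)(C)C(C)(C)C)c(O[C@@H](C=C)c2ccccc2)c1CCC(C)(C)O[Si](CC)(CC)CC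
A5 | alternative 3 | (S)-5-(tert-butyldimethylsilyloxy)-7-methoxy-8-(3-methyl-3-triethylsilyloxybutyl)flavanone | COc1cc(O[Si](C)(C)C(C)(C)C)c2c(c1CCC(C)(C)O[Si](CC)(CC)CC)O[C@H](c1ccccc1)CC2=O
A6 | alternative 3 | 1-[2-(benzyloxy)-6-(tert-butyldimethylsilyloxy)-4-methoxy-3-(3-methyl-3-triethylsilyloxybutyl)phenyl]-2-diazoethanone | COc1cc(O[Si](C)(C)C(C)(C)C)c(C(=O)C=[N+]=[N-])c(OCc2ccccc2)c1CCC(C)(C)O[Si](CC)(CC)CC
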